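**Plan**

- Retrosynthesis cuts first the ester O–CH3 bond on ring A, then the C1'–C6' bond of ring B. Ring B (C1' acyl, C2'/C6' OH, C4' CH3, C5' Cl) is an acylresorcinol, i.e. a Claisen-folded 3,5-diketo ester that a 6-substituted 2-pyranone can mask (pyranone C2 = C6', C3–Cl = C5', C4–CH3 = C4', C5 = C3', C6 = C2').
- The pyranone side chain is then cut at the ketone C(=O)–CH2 bond into lithiated 3-chloro-4,6-dimethylpyran-2-one and a ring A acyl imidazolide. Its neighbouring carboxyl is held as a tert-butyl ester and its phenol as a MOM ether.
- Ring A comes from 3,5-dihydroxybenzoic acid: tert-butyl ester, Vilsmeier formylation at C2, hydrogen-bond-guided MOM/methyl differentiation of the two phenols, Pinnick oxidation.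
- Forward order: ring A is present from the start, the pyranone is chlorinated and joined to it by C-acylation, acid frees carboxyl and phenol, Mg(OMe)2 closes ring B, and the acid is methylated last.
- The target has no stereocentre. The only geometric element, the cis relation of ester and keto chain across the chloroalkene of the opened pyranone, is inherited from the ring.

Key step: step 9

Remark: the unmasked keto acid that enters the ring B closure may rest partly as its ring lactol (3-hydroxyphthalide) tautomer; base returns it to the open keto carboxylate, so it is treated as the open form. The two starting materials are taken as commercial.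

**Route**

Step 1
Reactants: 1 3,5-dihydroxybenzoic acid
Product: 2 tert-butyl 3,5-dihydroxybenzoate
Conditions: Me2NCH(OtBu)2 (4 equiv), toluene, 80 °C
Reagents that add atoms: N,N-dimethylformamide di-tert-butyl acetal, CN(C)C(OC(C)(C)C)OC(C)(C)C
Why: Esterification by a formamide acetal, in which the acid protonates the reagent and the carboxylate takes up the tert-butyl group while the much less acidic phenols are left alone.

Step 2
Reactants: 2 tert-butyl 3,5-dihydroxybenzoate
Product: 3 tert-butyl 2-formyl-3,5-dihydroxybenzoate
Conditions: POCl3, DMF, MeCN, 0 °C to rt; then aq CH3CO2Na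
Reagents that add atoms: N,N-dimethylformamide, CN(C)C=O; water, O
Why: Vilsmeier–Haack formylation at C2, ortho to one hydroxyl and para to the other (the usual site in 5-substituted resorcinols), in a DMF-buffered medium at or below room temperature that a tert-butyl ester should tolerate.

Step 3
Reactants: 3 tert-butyl 2-formyl-3,5-dihydroxybenzoate
Product: 4 tert-butyl 2-formyl-3-hydroxy-5-(methoxymethoxy)benzoate
Conditions: MOMCl (1.05 equiv), iPr2NEt, CH2Cl2, 0 °C
Reagents that add atoms: chloromethyl methyl ether, COCCl
Why: Williamson-type O-alkylation that should pick the 5-OH, because the 3-OH is tied up in a hydrogen bond to the ortho formyl group whereas the 5-OH, para to that group, is the more acidic and more exposed phenol.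

Step 4
Reactants: 4 tert-butyl 2-formyl-3-hydroxy-5-(methoxymethoxy)benzoate
Product: 5 tert-butyl 2-formyl-3-methoxy-5-(methoxymethoxy)benzoate
Conditions: MeI, K2CO3, DMF, rt
Reagents that add atoms: iodomethane, CI
Why: Williamson methylation of the remaining chelated phenol under carbonate conditions that leave the aldehyde, the MOM acetal and the tert-butyl ester untouched.

Step 5
Reactants: 5 tert-butyl 2-formyl-3-methoxy-5-(methoxymethoxy)benzoate
Product: 6 2-(tert-butoxycarbonyl)-6-methoxy-4-(methoxymethoxy)benzoic acid
Conditions: NaClO2, NaH2PO4, 2-methylbut-2-ene, t-BuOH/H2O, 0 °C to rt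
Reagents that add atoms: sodium chlorite, [Na+].[O-]Cl=O
Why: Pinnick oxidation converts the hindered, non-enolisable aldehyde into the acid at buffered pH, the alkene scavenger removing HOCl before it can chlorinate the electron-rich ring.

Step 6
Reactants: 7 4,6-dimethyl-2H-pyran-2-one
Product: 8 3-chloro-4,6-dimethyl-2H-pyran-2-one
Conditions: SO2Cl2 (1.05 equiv), CH2Cl2, 0 °C to rt
Reagents that add atoms: sulfuryl chloride, ClS(Cl)(=O)=O
Why: Electrophilic substitution of the 2-pyranone at C3, where attack gives a cation spread over C4, C6 and the ring oxygen and where crowding is less than at C5 between the two methyl groups; a C5 chloro isomer, if it formed, would map onto the same ring B because the resorcinol is symmetric about its C1'–C4' axis.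

Step 7
Reactants: 6 2-(tert-butoxycarbonyl)-6-methoxy-4-(methoxymethoxy)benzoic acid; 8 3-chloro-4,6-dimethyl-2H-pyran-2-one
Product: 11 tert-butyl 2-[(3-chloro-4-methyl-2-oxo-2H-pyran-6-yl)acetyl]-3-methoxy-5-(methoxymethoxy)benzoate, via acyl imidazolide 9 (not isolated), via lithiated pyranone 10 (not isolated)
Conditions: 6, CDI, THF, rt, argon purge; added to 8 (3.3 equiv) and LiN(SiMe3)2 (3.2 equiv), THF, −78 to −30 °C; AcOH quench at low temperature
Reagents that add atoms: none
Why: Lateral lithiation of the 6-methyl group gives a delocalised carbanion that is C-acylated by the acyl imidazole in a crossed Claisen-type condensation; the extra equivalents of anion absorb the imidazole N–H and the acidic methylene of the product, and the tert-butyl ester is too hindered to be attacked by the product enolate.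

Step 8
Reactants: 11 tert-butyl 2-[(3-chloro-4-methyl-2-oxo-2H-pyran-6-yl)acetyl]-3-methoxy-5-(methoxymethoxy)benzoate
Product: 12 2-[(3-chloro-4-methyl-2-oxo-2H-pyran-6-yl)acetyl]-5-hydroxy-3-methoxybenzoic acid
Conditions: CF3CO2H/CH2Cl2 (1:2), H2O (5 equiv), 0 °C to rt
Reagents that add atoms: none
Why: Acidolysis (E1 cleavage of the tert-butyl ester and hydrolysis of the MOM acetal) frees acid and phenol in one operation under conditions to which the pyranone lactone is inert, with water present to intercept the methoxymethyl cation.

Step 9
Reactants: 12 2-[(3-chloro-4-methyl-2-oxo-2H-pyran-6-yl)acetyl]-5-hydroxy-3-methoxybenzoic acid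
Product: 14 2-(3-chloro-2,6-dihydroxy-4-methylbenzoyl)-5-hydroxy-3-methoxybenzoic acid, via ring-opened triketo ester 13 (not isolated)
Conditions: Mg(OMe)2 (8 equiv), MeOH, reflux; then cold 1 M HCl
Reagents that add atoms: none
Why: Methoxide adds to the lactone carbonyl (pyranone C2) and the ring opens to the methyl dienoate 13, in which ester and diketone chain remain cis across the chloroalkene because that geometry comes from the ring. The magnesium-chelated carbanion between the two ketones then attacks the ester carbon in a 6-exo-trig Claisen (Dieckmann-type) closure that forms the C1'–C6' bond, and loss of methoxide followed by enolisation gives the aromatic acylresorcinol with chlorine and methyl already in place. The closest known reaction type is the base-induced rearrangement of 6-(2-oxoalkyl)-2-pyranones to acylresorcinols and acylphloroglucinols. No stereocentre is formed. The step needs Claisen closure to win over aldol-type attack of the dienolate on the aroyl carbonyl and over closure onto ring A: the first should be secured by the doubly ortho-substituted, phenoxide-deactivated aroyl group and by magnesium chelation of the 1,3-diketone, the second by the ring A carboxyl being a carboxylate, which cannot serve as acyl donor, so no indanedione can arise.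

Step 10
Reactants: 14 2-(3-chloro-2,6-dihydroxy-4-methylbenzoyl)-5-hydroxy-3-methoxybenzoic acid
Product: 15 monochlorosulochrin
Conditions: MeI (1.1 equiv), KHCO3 (1.2 equiv), DMF, rt
Reagents that add atoms: iodomethane, CI
Why: Chemoselective SN2 O-alkylation of the carboxylate, the only group fully ionised by hydrogencarbonate, should give the normal methyl ester while the three phenols stay free.

**Compound list**

1 | 3,5-dihydroxybenzoic acid | O=C(O)c1cc(O)cc(O)c1 | starting material
2 | tert-butyl 3,5-dihydroxybenzoate | CC(C)(C)OC(=O)c1cc(O)cc(O)c1 | intermediate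
3 | tert-butyl 2-formyl-3,5-dihydroxybenzoate | CC(C)(C)OC(=O)c1cc(O)cc(O)c1C=O | intermediate
4 | tert-butyl 2-formyl-3-hydroxy-5-(methoxymethoxy)benzoate | CC(C)(C)OC(=O)c1cc(OCOC)cc(O)c1C=O | intermediate
5 | tert-butyl 2-formyl-3-methoxy-5-(methoxymethoxy)benzoate | CC(C)(C)OC(=O)c1cc(OCOC)cc(OC)c1C=O | intermediate
6 | 2-(tert-butoxycarbonyl)-6-methoxy-4-(methoxymethoxy)benzoic acid | CC(C)(C)OC(=O)c1cc(OCOC)cc(OC)c1C(=O)O | intermediate
7 | 4,6-dimethyl-2H-pyran-2-one | CC1=CC(C)=CC(=O)O1 | starting material
8 | 3-chloro-4,6-dimethyl-2H-pyran-2-one | CC1=CC(C)=C(Cl)C(=O)O1 | intermediate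
9 | tert-butyl 2-(1H-imidazol-1-ylcarbonyl)-3-methoxy-5-(methoxymethoxy)benzoate | CC(C)(C)OC(=O)c1cc(OCOC)cc(OC)c1C(=O)n1ccnc1 | intermediate (not isolated)
10 | [(3-chloro-4-methyl-2-oxo-2H-pyran-6-yl)methyl]lithium | [Li]CC1=CC(C)=C(Cl)C(=O)O1 | intermediate (not isolated)
11 | tert-butyl 2-[(3-chloro-4-methyl-2-oxo-2H-pyran-6-yl)acetyl]-3-methoxy-5-(methoxymethoxy)benzoate | CC(C)(C)OC(=O)c1cc(OCOC)cc(OC)c1C(=O)CC1=CC(C)=C(Cl)C(=O)O1 | intermediate
12 | 2-[(3-chloro-4-methyl-2-oxo-2H-pyran-6-yl)acetyl]-5-hydroxy-3-methoxybenzoic acid | O=C(O)c1cc(O)cc(OC)c1C(=O)CC1=CC(C)=C(Cl)C(=O)O1 | intermediate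
13 | 2-[(5E)-6-chloro-7-methoxy-5-methyl-3,7-dioxohept-5-enoyl]-5-hydroxy-3-methoxybenzoic acid (present as its magnesium enolate) | COC(=O)/C(Cl)=C(/C)CC(=O)CC(=O)c1c(OC)cc(O)cc1C(=O)O | intermediate (not isolated)
14 | 2-(3-chloro-2,6-dihydroxy-4-methylbenzoyl)-5-hydroxy-3-methoxybenzoic acid | O=C(O)c1cc(O)cc(OC)c1C(=O)c1c(O)cc(C)c(Cl)c1O | intermediate
15 | monochlorosulochrin, methyl 2-(3-chloro-2,6-dihydroxy-4-methylbenzoyl)-5-hydroxy-3-methoxybenzoate | COC(=O)c1cc(O)cc(OC)c1C(=O)c1c(O)cc(C)c(Cl)c1O | target

**Step count**

Total: 10 steps. Longest linear sequence: 9 steps (steps 1–5 and 7–10); step 6 is a one-step side branch.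

**Steps most likely to fail**

Step 7. Acyl transfer from a doubly ortho-substituted, electron-rich acyl imidazole to a stabilised anion may be slow. Self-condensation of the lithiated pyranone, metalation at the 4-methyl group, or collapse of the imidazolide onto its neighbouring tert-butyl ester could then take over. The fallback changes the oxidation level of the electrophile and sets out from aldehyde 5 (step 5 is then skipped) and chloropyranone 8. The lithiated pyranone would be added to the far more electrophilic aldehyde at −78 °C and quenched cold with acetic acid, so that the alkoxide does not lactonise onto the ester. This should give racemic tert-butyl 2-[2-(3-chloro-4-methyl-2-oxo-2H-pyran-6-yl)-1-hydroxyethyl]-3-methoxy-5-(methoxymethoxy)benzoate F1. Oxidation of the benzylic alcohol with Dess–Martin periodinane buffered by NaHCO3 comes back to the route at 11.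

Step 9. The opened dienolate may close in the aldol sense onto the aroyl carbonyl with loss of chloride, may simply relactonise to 12 on acidification, or may fall out of methanol as an unreactive polyanionic magnesium salt. The fallback makes ring B first and joins it to ring A as an aryllithium; it sets out from aldehyde 5.
- Commercial orcinol would be chlorinated with SO2Cl2 to 4-chloro-5-methylbenzene-1,3-diol F2.
- MOMCl and iPr2NEt would convert it into 2-chloro-1,5-bis(methoxymethoxy)-3-methylbenzene F3.
- n-BuLi should lithiate F3 between the two MOM ethers; addition to 5 at −78 °C with a cold quench should give racemic tert-butyl 2-{[3-chloro-2,6-bis(methoxymethoxy)-4-methylphenyl](hydroxy)methyl}-3-methoxy-5-(methoxymethoxy)benzoate F4.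
- Dess–Martin oxidation would give tert-butyl 2-[3-chloro-2,6-bis(methoxymethoxy)-4-methylbenzoyl]-3-methoxy-5-(methoxymethoxy)benzoate F5.
- CF3CO2H with a thiol scavenger would remove the tert-butyl ester and all three MOM groups, returning to the route at acid 14.

Step 2. The tert-butyl group may be lost in the acidic chloroiminium medium, or formylation may drift to C4 between the two hydroxyls because of crowding next to the bulky ester. The fallback carries out formylation and phenol differentiation on the methyl ester and exchanges the ester afterwards; it sets out from acid 1.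
- Fischer esterification (MeOH, H2SO4) would give methyl 3,5-dihydroxybenzoate F6.
- POCl3/DMF would give methyl 2-formyl-3,5-dihydroxybenzoate F7.
- MOMCl/iPr2NEt would give methyl 2-formyl-3-hydroxy-5-(methoxymethoxy)benzoate F8.
- MeI/K2CO3 would give methyl 2-formyl-3-methoxy-5-(methoxymethoxy)benzoate F9.
- LiOH in THF/H2O would give 2-formyl-3-methoxy-5-(methoxymethoxy)benzoic acid F10.
- O-tert-butyl-N,N'-diisopropylisourea in CH2Cl2 would esterify the open-chain acid and come back to the route at 5.

**Further compounds**

F1 | step 7 | tert-butyl 2-[2-(3-chloro-4-methyl-2-oxo-2H-pyran-6-yl)-1-hydroxyethyl]-3-methoxy-5-(methoxymethoxy)benzoate (racemic) | CC(C)(C)OC(=O)c1cc(OCOC)cc(OC)c1C(O)CC1=CC(C)=C(Cl)C(=O)O1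
F2 | step 9 | 4-chloro-5-methylbenzene-1,3-diol | Cc1cc(O)cc(O)c1Cl
F3 | step 9 | 2-chloro-1,5-bis(methoxymethoxy)-3-methylbenzene | Cc1cc(OCOC)cc(OCOC)c1Cl
F4 | step 9 | tert-butyl 2-{[3-chloro-2,6-bis(methoxymethoxy)-4-methylphenyl](hydroxy)methyl}-3-methoxy-5-(methoxymethoxy)benzoate (racemic) | CC(C)(C)OC(=O)c1cc(OCOC)cc(OC)c1C(O)c1c(OCOC)cc(C)c(Cl)c1OCOC
F5 | step 9 | tert-butyl 2-[3-chloro-2,6-bis(methoxymethoxy)-4-methylbenzoyl]-3-methoxy-5-(methoxymethoxy)benzoate | CC(C)(C)OC(=O)c1cc(OCOC)cc(OC)c1C(=O)c1c(OCOC)cc(C)c(Cl)c1OCOC
F6 | step 2 | methyl 3,5-dihydroxybenzoate | COC(=O)c1cc(O)cc(O)c1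
F7 | step 2 | methyl 2-formyl-3,5-dihydroxybenzoate | COC(=O)c1cc(O)cc(O)c1C=O
F8 | step 2 | methyl 2-formyl-3-hydroxy-5-(methoxymethoxy)benzoate | COC(=O)c1cc(OCOC)cc(O)c1C=O
F9 | step 2 | methyl 2-formyl-3-methoxy-5-(methoxymethoxy)benzoate | COC(=O)c1cc(OCOC)cc(OC)c1C=O
F10 | step 2 | 2-formyl-3-methoxy-5-(methoxymethoxy)benzoic acid | O=Cc1c(OC)cc(OCOC)cc1C(=O)O
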